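The six-membered ring is numbered as a 7-oxabicyclo[4.1.0]hept-4-ene (C1 quaternary epoxide carbon, C2 OMe, C3 OBz, C4=C5, C6 epoxide CH). It is disconnected to a 3-substituted furan and a two-carbon acetylene equivalent: the furan oxygen is the future methoxy oxygen on C2, furan C2/C5 are C2/C5 and furan C3/C4 are C1/C6. One Diels–Alder reaction of furan-3-ylmethyl benzoate with (Z)-1,2-bis(phenylsulfonyl)ethene forms C2–C3 and C4–C5 together (C4–C5 first as a single bond, which becomes the alkene when the bridge is opened). The symmetric dienophile removes any regiochemical question. Desulfonylation, catalyst-controlled trans opening of the oxygen bridge by benzoate, hydroxyl-directed epoxidation and O-methylation complete the route.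

Key step: step 2

Remark: compounds 4 and 5 are racemic, and their SMILES show the enantiomer that leads to the target. The single enantiomer is selected in step 4 by the chiral catalyst, so at most half of 5 can end in 6. The ligand is (R)-1-[(S)-2-(diphenylphosphino)ferrocenyl]ethyldi-tert-butylphosphine, written (R,S)-PPF-PtBu2. Which antipode opens (1S,4R)-5 at C4–O has to be confirmed in the first run; both antipodes are commercial.

Step 1
Reactants: 1 furan-3-ylmethanol
Product: 2 furan-3-ylmethyl benzoate
Conditions: BzCl, Et3N, DMAP (cat.), CH2Cl2, 0 °C to rt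
Reagents that add atoms: benzoyl chloride O=C(Cl)c1ccccc1
Why: Acylation of a primary alcohol with an acid chloride and amine base should install the ester that stays in the target as the CH2OBz group; no stereocenter is involved.

Step 2
Reactants: 2 furan-3-ylmethyl benzoate; 3 (Z)-1,2-bis(phenylsulfonyl)ethene
Product: 4 racemic [(1R,4S,5R,6S)-5,6-bis(phenylsulfonyl)-7-oxabicyclo[2.2.1]hept-2-en-2-yl]methyl benzoate (endo,cis-disulfone drawn; an exo isomer converges in step 3)
Conditions: CH2Cl2, rt, dark, 2 in slight excess
Reagents that add atoms: none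
Why: A concerted, suprafacial Diels–Alder [4+2] cycloaddition of the furan diene with the electron-poor cis-disulfone, the established use of 3 as an acetylene equivalent towards furans. It closes the carbocycle in an intermolecular [4+2] mode by joining furan C2 and C5 to the two alkene carbons of 3, and the furan oxygen is left as the 1,4-bridge that later becomes the methoxy oxygen. The two bridgehead stereocenters form as a racemate whose relative configuration is enforced by the bridge. The two sulfonyl-bearing centers are cis from the Z geometry of 3 and, like their endo or exo orientation, do not matter because both carbons become sp2 in step 3. Regioselectivity is not needed because 3 is symmetric, which is the reason for choosing it, and the reversibility typical of furan adducts is countered by the high reactivity of 3 at room temperature. The absolute configuration is selected later, in step 4.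

Step 3
Reactants: 4 racemic bis(phenylsulfonyl) adduct
Product: 5 racemic [(1S,4R)-7-oxabicyclo[2.2.1]hepta-2,5-dien-2-yl]methyl benzoate
Conditions: 2% Na(Hg), NaH2PO4, MeOH–THF, −20 °C
Reagents that add atoms: none
Why: Reductive 1,2-elimination of a vicinal disulfone with buffered sodium amalgam (Julia-type desulfonylation) should unveil the second alkene; the bridgehead centers are untouched and their descriptors change only through the CIP priorities.

Step 4
Reactants: 5 racemic [(1S,4R)-7-oxabicyclo[2.2.1]hepta-2,5-dien-2-yl]methyl benzoate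
Product: 6 [(5R,6R)-5-(benzoyloxy)-6-hydroxycyclohexa-1,3-dien-1-yl]methyl benzoate
Conditions: [Rh(cod)Cl]2 (2.5 mol %), (R,S)-PPF-PtBu2 (6 mol %), PhCO2H, Et3N, THF, 60 °C
Reagents that add atoms: benzoic acid O=C(O)c1ccccc1
Why: Rhodium-catalysed asymmetric ring opening of an oxabicyclic alkene with a carboxylate, run as a regiodivergent resolution: the chiral monovalent rhodium complex should bind the unsubstituted alkene on its exo face and cleave the bridgehead C–O bond of one absolute sense in both enantiomers (C4–O in (1S,4R)-5), benzoate then attacks the allyl-rhodium unit at C6 anti to the metal (SN2′), which sets OH and OBz trans and creates the C4=C5 alkene, while the other enantiomer is opened at C1–O to a separable constitutional isomer.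

Step 5
Reactants: 6 [(5R,6R)-5-(benzoyloxy)-6-hydroxycyclohexa-1,3-dien-1-yl]methyl benzoate
Product: 7 [(1S,2S,3R,6R)-3-(benzoyloxy)-2-hydroxy-7-oxabicyclo[4.1.0]hept-4-en-1-yl]methyl benzoate
Conditions: VO(acac)2 (5 mol %), t-BuOOH (in decane), CH2Cl2, 0 °C to rt
Reagents that add atoms: tert-butyl hydroperoxide CC(C)(C)OO
Why: Vanadium-catalysed hydroxyl-directed epoxidation should oxidise only the trisubstituted alkene that is allylic to the free hydroxyl, and the vanadate ester delivers oxygen from the face of that hydroxyl, so both epoxide centers are set cis to the C2 oxygen.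

Step 6
Reactants: 7 [(1S,2S,3R,6R)-3-(benzoyloxy)-2-hydroxy-7-oxabicyclo[4.1.0]hept-4-en-1-yl]methyl benzoate
Product: 8 [(1R,2S,3R,6R)-3-(benzoyloxy)-2-methoxy-7-oxabicyclo[4.1.0]hept-4-en-1-yl]methyl benzoate (target)
Conditions: Me3OBF4, 1,8-bis(dimethylamino)naphthalene, 4 Å molecular sieves, CH2Cl2, 0 °C to rt
Reagents that add atoms: trimethyloxonium tetrafluoroborate C[O+](C)C.F[B-](F)(F)F
Why: O-Methylation of a hindered secondary alcohol with an oxonium salt and a non-nucleophilic proton scavenger avoids alkoxide formation, so the neighbouring benzoates should not migrate; no stereocenter is touched, and the C1 descriptor changes from S to R only through the CIP priorities.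

Compound list
1 | furan-3-ylmethanol | OCc1ccoc1 | starting material
2 | furan-3-ylmethyl benzoate | O=C(OCc1ccoc1)c1ccccc1 | intermediate
3 | (Z)-1,2-bis(phenylsulfonyl)ethene | O=S(=O)(/C=C\S(=O)(=O)c1ccccc1)c1ccccc1 | starting material
4 | racemic [(1R,4S,5R,6S)-5,6-bis(phenylsulfonyl)-7-oxabicyclo[2.2.1]hept-2-en-2-yl]methyl benzoate | O=C(OCC1=C[C@H]2[C@@H](S(=O)(=O)c3ccccc3)[C@@H](S(=O)(=O)c3ccccc3)[C@@H]1O2)c1ccccc1 | intermediate
5 | racemic [(1S,4R)-7-oxabicyclo[2.2.1]hepta-2,5-dien-2-yl]methyl benzoate | O=C(OCC1=C[C@H]2C=C[C@@H]1O2)c1ccccc1 | intermediate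
6 | [(5R,6R)-5-(benzoyloxy)-6-hydroxycyclohexa-1,3-dien-1-yl]methyl benzoate | O=C(OCC1=CC=C[C@@H](OC(=O)c2ccccc2)[C@@H]1O)c1ccccc1 | intermediate
7 | [(1S,2S,3R,6R)-3-(benzoyloxy)-2-hydroxy-7-oxabicyclo[4.1.0]hept-4-en-1-yl]methyl benzoate | O[C@H]1[C@H](OC(=O)c2ccccc2)C=C[C@H]2O[C@]21COC(=O)c1ccccc1 | intermediate
8 | [(1R,2S,3R,6R)-3-(benzoyloxy)-2-methoxy-7-oxabicyclo[4.1.0]hept-4-en-1-yl]methyl benzoate | CO[C@H]1[C@H](OC(=O)c2ccccc2)C=C[C@H]2O[C@]21COC(=O)c1ccccc1 | target

Total step count: 6. Longest linear sequence: 6 steps (from 1).

Steps most likely to fail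

Step 4. The chiral rhodium complex may not dictate which bridgehead C–O bond is cleaved; substrate bias would then open both enantiomers of 5 at C4–O and give 6 in low enantiomeric purity. The fallback sets out from 5 and separates ring opening from enantiomer selection. 5 is opened with benzoic acid under an achiral catalyst ([Rh(cod)Cl]2, 1,1′-bis(diphenylphosphino)ferrocene, Et3N, THF), relying only on the substrate preference for cleavage of C4–O. This should give racemic material, that is 6 together with its enantiomer [(5S,6S)-5-(benzoyloxy)-6-hydroxycyclohexa-1,3-dien-1-yl]methyl benzoate F1. A lipase-catalysed kinetic resolution by transesterification with vinyl acetate, with the lipase chosen in a screen for acetylation of F1, should convert F1 into [(5S,6S)-6-(acetyloxy)-5-(benzoyloxy)cyclohexa-1,3-dien-1-yl]methyl benzoate F2 and leave 6. After chromatography the route is rejoined at 6.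

Step 3. The allylic benzoate may be cleaved reductively or by methanolysis under the amalgam conditions. The fallback sets out from 1 and introduces the benzoate after the reduction. 1 and 3 (CH2Cl2, rt) should give racemic [(1R,4S,5R,6S)-5,6-bis(phenylsulfonyl)-7-oxabicyclo[2.2.1]hept-2-en-2-yl]methanol F3. Na(Hg) with NaH2PO4 in MeOH–THF at −20 °C should then give racemic [(1S,4R)-7-oxabicyclo[2.2.1]hepta-2,5-dien-2-yl]methanol F4. Benzoylation (BzCl, pyridine, 0 °C) returns to the route at 5.

Step 5. The secondary dienol may be oxidised to a dienone that aromatises, or oxygen transfer may lack facial control. The fallback sets out from 4 and installs the epoxide before the ring is opened, on the convex face of the bicycle. mCPBA (CH2Cl2, NaHCO3) should epoxidise the only alkene of 4 from the exo face to give racemic [6,7-bis(phenylsulfonyl)-3,8-dioxatricyclo[3.2.1.0^2,4]oct-2-yl]methyl benzoate F5. Na(Hg) as in step 3 should then give racemic (3,8-dioxatricyclo[3.2.1.0^2,4]oct-6-en-2-yl)methyl benzoate F6. The rhodium-catalysed ring opening of step 4 (benzoic acid, same chiral ligand, Bu4NI as additive, higher temperature for this less activated alkene) should open one enantiomer of F6 to 7, with the epoxide already cis to the new hydroxyl, and the other enantiomer to a separable regioisomer. The route is rejoined at 7.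

Further compounds
F1 | step 4 | [(5S,6S)-5-(benzoyloxy)-6-hydroxycyclohexa-1,3-dien-1-yl]methyl benzoate | O=C(OCC1=CC=C[C@H](OC(=O)c2ccccc2)[C@H]1O)c1ccccc1
F2 | step 4 | [(5S,6S)-6-(acetyloxy)-5-(benzoyloxy)cyclohexa-1,3-dien-1-yl]methyl benzoate | O=C(OCC1=CC=C[C@H](OC(=O)c2ccccc2)[C@H]1OC(C)=O)c1ccccc1
F3 | step 3 | racemic [(1R,4S,5R,6S)-5,6-bis(phenylsulfonyl)-7-oxabicyclo[2.2.1]hept-2-en-2-yl]methanol | OCC1=C[C@H]2[C@@H](S(=O)(=O)c3ccccc3)[C@@H](S(=O)(=O)c3ccccc3)[C@@H]1O2
F4 | step 3 | racemic [(1S,4R)-7-oxabicyclo[2.2.1]hepta-2,5-dien-2-yl]methanol | OCC1=C[C@H]2C=C[C@@H]1O2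
F5 | step 5 | racemic [6,7-bis(phenylsulfonyl)-3,8-dioxatricyclo[3.2.1.0^2,4]oct-2-yl]methyl benzoate (exo-epoxide, endo,cis-disulfone) | O=C(OC[C@@]12O[C@@H]1[C@H]3[C@@H](S(=O)(=O)c4ccccc4)[C@@H](S(=O)(=O)c4ccccc4)[C@@H]2O3)c1ccccc1
F6 | step 5 | racemic (3,8-dioxatricyclo[3.2.1.0^2,4]oct-6-en-2-yl)methyl benzoate (exo-epoxide) | O=C(OC[C@@]12O[C@@H]1[C@H]3C=C[C@@H]2O3)c1ccccc1
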